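**Retrosynthetic overview**
1. Last bonds: acylation of O9 of a 2-O-silyl 9-hydroxy germacranolide with silyl-protected (Z)-2-(hydroxymethyl)but-2-enoic acid (made by vinylalumination of ethyl but-2-ynoate), then global desilylation.
2. Key disconnection (C6–C7 plus O6–C12, one operation): CrCl2 reductive cyclisation of an enal that hangs from the carbinol carbon (C9) of a 3-(bromomethyl)-5,6-dihydropyran-2-one. The ten-membered carbocycle and the trans gamma-lactone form together, the six-membered lactone opens and frees O9, and C9 relays its configuration to C7 and C6.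
3. Six-membered lactone template: acylation of a C9 homoallylic alcohol with 2-(bromomethyl)acrylic acid, then ring-closing metathesis; C9 comes from Brown allylation of a (Z)-enal.
4. (Z)-Enal from a Z-bromoalkene (hydroxyl-directed hydroalumination–bromination of a propargylic alcohol), which comes from an enantioselective vinylogous Mukaiyama aldol of but-2-ynal (sets C2 and the 4E alkene).
5. Ring order: six-membered lactone template first (temporary), then ten-membered ring and gamma-lactone in the same operation.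

Assumption: germacrane numbering is used (lactone oxygen on C6, ester on C9, hydroxyl on C2); the SMILES is read as 2R,6R,7S,9S with 1(10)Z and 4E alkenes and a (Z)-2-(hydroxymethyl)but-2-enoyl ester; but-2-ynal is bought. TBS = tert-butyldimethylsilyl.

**Route**

Step 1
Reactants: 1 methyl 3-methylbut-2-enoate
Product: 3 tert-butyl[(1-methoxy-3-methylbuta-1,3-dien-1-yl)oxy]dimethylsilane, via lithium dienolate 2 (not isolated)
Conditions: LiN(i-Pr)2, THF, −78 °C; then t-BuMe2SiCl, DMPU, −78 °C to rt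
Reagents that add atoms: tert-butyldimethylsilyl chloride, CC(C)(C)[Si](C)(C)Cl
Why: The amide base removes a gamma-proton of the senecioate to give the cross-conjugated lithium dienolate, which is silylated on oxygen (silyl ketene acetal formation); no stereocentre is formed.

Step 2
Reactants: 3 tert-butyl[(1-methoxy-3-methylbuta-1,3-dien-1-yl)oxy]dimethylsilane; 4 but-2-ynal
Product: 5 methyl (2E,5R)-5-hydroxy-3-methyloct-2-en-6-ynoate
Conditions: SiCl4 (1.1 equiv), (R,R)-binaphthyldiamine-derived bisphosphoramide (Denmark catalyst, 5 mol %), i-Pr2NEt (10 mol %), CH2Cl2, −78 °C; aq. NaHCO3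
Reagents that add atoms: none
Why: Denmark-type vinylogous Mukaiyama aldol (SiCl4 activated by the chiral bisphosphoramide): the gamma-carbon of 3 adds to the Re face of the ynal bound to the chiral trichlorosilyl cation, which sets the carbinol as R and gives only the E-enoate (the catalyst enantiomer used is the one that delivers this sense, to be confirmed by Mosher analysis).

Step 3
Reactants: 5 methyl (2E,5R)-5-hydroxy-3-methyloct-2-en-6-ynoate
Product: 7 (2E,5R,6Z)-7-bromo-3-methylocta-2,6-diene-1,5-diol, via cyclic alkenylalanate 6 (not isolated)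
Conditions: NaAlH2(OCH2CH2OMe)2 (Red-Al, 4 equiv), THF, 0 °C to rt; then N-bromosuccinimide (excess), −78 to 0 °C
Reagents that add atoms: N-bromosuccinimide, O=C1CCC(=O)N1Br
Why: The propargylic alkoxide directs a trans-hydroalumination that puts aluminium on the distal alkyne carbon, bromination with retention gives the Z-bromoalkene, and the same hydride reduces the enoate ester to the allylic alcohol (Corey-type hydroalumination–halogenation); the carbinol centre is untouched.

Step 4
Reactants: 7 (2E,5R,6Z)-7-bromo-3-methylocta-2,6-diene-1,5-diol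
Product: 8 (2E,5R,6Z)-7-bromo-1,5-bis(TBS-oxy)-3-methylocta-2,6-diene
Conditions: t-BuMe2SiCl, imidazole, DMF, rt
Reagents that add atoms: tert-butyldimethylsilyl chloride, CC(C)(C)[Si](C)(C)Cl
Why: Corey silylation protects both hydroxyl groups so that the lithiation and the later acylation are clean; no stereocentre changes.

Step 5
Reactants: 8 (2E,5R,6Z)-7-bromo-1,5-bis(TBS-oxy)-3-methylocta-2,6-diene
Product: 10 (2Z,4R,6E)-4,8-bis(TBS-oxy)-2,6-dimethylocta-2,6-dienal, via alkenyllithium 9 (not isolated)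
Conditions: t-BuLi (2.1 equiv), Et2O, −78 °C; then DMF, −78 to 0 °C; H2O
Reagents that add atoms: N,N-dimethylformamide, CN(C)C=O
Why: Bromine–lithium exchange at −78 °C keeps the alkene geometry and the alkenyllithium is formylated by DMF (Bouveault formylation) to the Z-enal.

Step 6
Reactants: 10 (2Z,4R,6E)-4,8-bis(TBS-oxy)-2,6-dimethylocta-2,6-dienal
Product: 11 (4S,5Z,7R,9E)-7,11-bis(TBS-oxy)-5,9-dimethylundeca-1,5,9-trien-4-ol
Conditions: (−)-Ipc2B(allyl), Et2O, −78 °C; then NaOH, H2O2, 0 °C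
Reagents that add atoms: (−)-B-allyldiisopinocampheylborane, C=CCB([C@@H]1C[C@@H]2C[C@@H](C2(C)C)[C@H]1C)[C@@H]1C[C@@H]2C[C@@H](C2(C)C)[C@H]1C
Why: Brown allylboration: the (−)-Ipc2B reagent delivers the allyl group to the Si face of the enal through a chair transition state, which sets the new carbinol (C9 of the germacrane) as S under reagent control.

Step 7
Reactants: 11 (4S,5Z,7R,9E)-7,11-bis(TBS-oxy)-5,9-dimethylundeca-1,5,9-trien-4-ol; 12 2-(bromomethyl)prop-2-enoic acid
Product: 13 (4S,5Z,7R,9E)-7,11-bis(TBS-oxy)-5,9-dimethylundeca-1,5,9-trien-4-yl 2-(bromomethyl)prop-2-enoate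
Conditions: N,N'-dicyclohexylcarbodiimide, DMAP (10 mol %), CH2Cl2, −20 to 0 °C
Reagents that add atoms: none
Why: Steglich esterification of the secondary allylic alcohol with the commercial acid; low temperature and catalytic DMAP spare the allylic bromide.

Step 8
Reactants: 13 (4S,5Z,7R,9E)-7,11-bis(TBS-oxy)-5,9-dimethylundeca-1,5,9-trien-4-yl 2-(bromomethyl)prop-2-enoate
Product: 14 (6S)-6-[(2Z,4R,6E)-4,8-bis(TBS-oxy)-6-methylocta-2,6-dien-2-yl]-3-(bromomethyl)-5,6-dihydro-2H-pyran-2-one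
Conditions: second-generation Hoveyda–Grubbs catalyst (10 mol %), toluene, 80 °C, 5 mM
Reagents that add atoms: none
Why: Ring-closing metathesis between the terminal alkene and the acrylate alkene closes the unsaturated six-membered lactone with loss of ethene, the trisubstituted alkenes being inert; the stereocentres are not involved.

Step 9
Reactants: 14 (6S)-6-[(2Z,4R,6E)-4,8-bis(TBS-oxy)-6-methylocta-2,6-dien-2-yl]-3-(bromomethyl)-5,6-dihydro-2H-pyran-2-one
Product: 15 (6S)-3-(bromomethyl)-6-[(2Z,4R,6E)-8-hydroxy-6-methyl-4-(TBS-oxy)octa-2,6-dien-2-yl]-5,6-dihydro-2H-pyran-2-one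
Conditions: camphorsulfonic acid (10 mol %), MeOH–CH2Cl2 (1:1), 0 °C
Reagents that add atoms: none
Why: Acid-catalysed methanolysis removes the unhindered primary allylic silyl ether much faster than the secondary one (selective desilylation).

Step 10
Reactants: 15 (6S)-3-(bromomethyl)-6-[(2Z,4R,6E)-8-hydroxy-6-methyl-4-(TBS-oxy)octa-2,6-dien-2-yl]-5,6-dihydro-2H-pyran-2-one
Product: 16 (2E,5R,6Z)-7-[(2S)-5-(bromomethyl)-6-oxo-3,6-dihydro-2H-pyran-2-yl]-3-methyl-5-(TBS-oxy)octa-2,6-dienal
Conditions: MnO2 (20 equiv), CH2Cl2, rt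
Reagents that add atoms: none
Why: MnO2 oxidises the primary allylic alcohol to the E-enal under neutral conditions that leave the allylic bromide, the lactone and the silyl ether alone (allylic oxidation).

Step 11
Reactants: 16 (2E,5R,6Z)-7-[(2S)-5-(bromomethyl)-6-oxo-3,6-dihydro-2H-pyran-2-yl]-3-methyl-5-(TBS-oxy)octa-2,6-dienal
Product: 18 (1(10)Z,2R,4E,6R,7S,9S)-9-hydroxy-2-(TBS-oxy)germacra-1(10),4,11(13)-trien-12,6-olide, via bridged hydroxy delta-lactone 17 (not isolated)
Conditions: CrCl2 (8 equiv), THF–DMF (4:1), rt, slow addition to 3 mM; aq. NH4Cl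
Reagents that add atoms: none
Why: Proposed new method: two equivalents of divalent chromium turn the allylic bromide into an allylchromium (trivalent chromium) that adds through its ring carbon C7 to the tethered enal in a chair Zimmerman–Traxler transition state – the closest known chemistry is the CrCl2-mediated Nozaki–Hiyama–Kishi-type macrocyclisation–lactonisation of acyclic 2-(bromomethyl)acrylates used for germacranolides and the Barbier addition of 3-(bromomethyl)butenolides to aldehydes – and because the aldehyde hangs from C9 of the six-membered lactone it can only reach the face of C7 cis to that substituent (1,3-diaxial bridge, bicyclo[7.3.1] intermediate 17), which sets C7 as S from C9, the anti (E-crotyl-type) transition state sets C6 as R, and the chromium alkoxide then attacks the lactone carbonyl so that the strained bridged delta-lactone collapses to the trans-fused gamma-lactone and releases O9.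

Step 12
Reactants: 19 ethyl but-2-ynoate
Product: 21 ethyl (2Z)-2-(hydroxymethyl)but-2-enoate, via alkenylalane 20 (not isolated)
Conditions: i-Bu2AlH, N-methylmorpholine N-oxide, THF, 0 °C; then HCHO (gas from paraformaldehyde), 0 °C to rt
Reagents that add atoms: formaldehyde, C=O
Why: Vinylalumination: syn-hydroalumination of the ynoate by the i-Bu2AlH–amine oxide complex gives the alpha-alumino enoate with the methyl cis to the ester, and hydroxymethylation with retention gives the Z (angelate-type) isomer that a Baylis–Hillman route would not give.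

Step 13
Reactants: 21 ethyl (2Z)-2-(hydroxymethyl)but-2-enoate
Product: 22 ethyl (2Z)-2-[(TBS-oxy)methyl]but-2-enoate
Conditions: t-BuMe2SiCl, imidazole, CH2Cl2, rt
Reagents that add atoms: tert-butyldimethylsilyl chloride, CC(C)(C)[Si](C)(C)Cl
Why: Corey silylation of the primary alcohol; the alkene geometry is not affected.

Step 14
Reactants: 22 ethyl (2Z)-2-[(TBS-oxy)methyl]but-2-enoate
Product: 23 (2Z)-2-[(TBS-oxy)methyl]but-2-enoic acid
Conditions: LiOH, THF–H2O, 0 °C to rt; then aq. HCl to pH 4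
Reagents that add atoms: lithium hydroxide, [Li+].[OH-]
Why: Saponification at low temperature cleaves the ethyl ester without isomerising the Z-alkene or removing the silyl ether.

Step 15
Reactants: 18 (1(10)Z,2R,4E,6R,7S,9S)-9-hydroxy-2-(TBS-oxy)germacra-1(10),4,11(13)-trien-12,6-olide; 23 (2Z)-2-[(TBS-oxy)methyl]but-2-enoic acid
Product: 25 (1(10)Z,2R,4E,6R,7S,9S)-2-(TBS-oxy)-9-({(2Z)-2-[(TBS-oxy)methyl]but-2-enoyl}oxy)germacra-1(10),4,11(13)-trien-12,6-olide, via mixed anhydride 24 (not isolated)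
Conditions: 23, 2,4,6-trichlorobenzoyl chloride, Et3N, toluene, 0 °C; then 18, DMAP, 0 °C to rt
Reagents that add atoms: none
Why: Yamaguchi esterification: the mixed anhydride acylates the hindered C9 allylic alcohol, and short contact with DMAP at 0 °C limits Z-to-E isomerisation of the angelate-type acyl group; no stereocentre is touched.

Step 16
Reactants: 25 (1(10)Z,2R,4E,6R,7S,9S)-2-(TBS-oxy)-9-({(2Z)-2-[(TBS-oxy)methyl]but-2-enoyl}oxy)germacra-1(10),4,11(13)-trien-12,6-olide
Product: 26 CNP0273961.1, (1(10)Z,2R,4E,6R,7S,9S)-2-hydroxy-9-{[(2Z)-2-(hydroxymethyl)but-2-enoyl]oxy}germacra-1(10),4,11(13)-trien-12,6-olide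
Conditions: HF·pyridine, pyridine, THF, 0 °C to rt
Reagents that add atoms: none
Why: Buffered HF·pyridine cleaves both silyl ethers (global desilylation) without base, so the alpha-methylene lactone, the allylic ester, the alkene geometries and the four stereocentres survive.

**Compound list**
1 | methyl 3-methylbut-2-enoate | COC(=O)C=C(C)C | starting material
2 | lithium 1-methoxy-3-methylbuta-1,3-dien-1-olate | [Li]OC(OC)=CC(C)=C | intermediate (not isolated)
3 | tert-butyl[(1-methoxy-3-methylbuta-1,3-dien-1-yl)oxy]dimethylsilane (ketene acetal geometry immaterial) | C=C(C)C=C(OC)O[Si](C)(C)C(C)(C)C | intermediate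
4 | but-2-ynal | CC#CC=O | starting material
5 | methyl (2E,5R)-5-hydroxy-3-methyloct-2-en-6-ynoate | COC(=O)/C=C(\C)C[C@@H](O)C#CC | intermediate
6 | cyclic alkenylalanate, drawn as the disodium salt of (5R)-2,2-bis(2-methoxyethoxy)-3-methyl-5-[(2E)-2-methyl-4-oxidobut-2-en-1-yl]-2,5-dihydro-1,2-oxaluminol-2-uide | [Na+].[Na+].[O-]C/C=C(\C)C[C@H]1O[Al-](OCCOC)(OCCOC)C(C)=C1 | intermediate (not isolated)
7 | (2E,5R,6Z)-7-bromo-3-methylocta-2,6-diene-1,5-diol | OC/C=C(\C)C[C@@H](O)/C=C(/C)Br | intermediate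
8 | (2E,5R,6Z)-7-bromo-1,5-bis(TBS-oxy)-3-methylocta-2,6-diene | CC(C)(C)[Si](C)(C)OC/C=C(\C)C[C@@H](O[Si](C)(C)C(C)(C)C)/C=C(/C)Br | intermediate
9 | alkenyllithium from 8 (lithium in place of bromine, alkene geometry retained) | CC(C)(C)[Si](C)(C)OC/C=C(\C)C[C@@H](O[Si](C)(C)C(C)(C)C)/C=C(/C)[Li] | intermediate (not isolated)
10 | (2Z,4R,6E)-4,8-bis(TBS-oxy)-2,6-dimethylocta-2,6-dienal | CC(C)(C)[Si](C)(C)OC/C=C(\C)C[C@@H](O[Si](C)(C)C(C)(C)C)/C=C(/C)C=O | intermediate
11 | (4S,5Z,7R,9E)-7,11-bis(TBS-oxy)-5,9-dimethylundeca-1,5,9-trien-4-ol | CC(C)(C)[Si](C)(C)OC/C=C(\C)C[C@@H](O[Si](C)(C)C(C)(C)C)/C=C(/C)[C@@H](O)CC=C | intermediate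
12 | 2-(bromomethyl)prop-2-enoic acid | OC(=O)C(=C)CBr | starting material
13 | (4S,5Z,7R,9E)-7,11-bis(TBS-oxy)-5,9-dimethylundeca-1,5,9-trien-4-yl 2-(bromomethyl)prop-2-enoate | CC(C)(C)[Si](C)(C)OC/C=C(\C)C[C@@H](O[Si](C)(C)C(C)(C)C)/C=C(/C)[C@@H](OC(=O)C(=C)CBr)CC=C | intermediate
14 | (6S)-6-[(2Z,4R,6E)-4,8-bis(TBS-oxy)-6-methylocta-2,6-dien-2-yl]-3-(bromomethyl)-5,6-dihydro-2H-pyran-2-one | CC(C)(C)[Si](C)(C)OC/C=C(\C)C[C@@H](O[Si](C)(C)C(C)(C)C)/C=C(/C)[C@@H]1CC=C(CBr)C(=O)O1 | intermediate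
15 | (6S)-3-(bromomethyl)-6-[(2Z,4R,6E)-8-hydroxy-6-methyl-4-(TBS-oxy)octa-2,6-dien-2-yl]-5,6-dihydro-2H-pyran-2-one | OC/C=C(\C)C[C@@H](O[Si](C)(C)C(C)(C)C)/C=C(/C)[C@@H]1CC=C(CBr)C(=O)O1 | intermediate
16 | (2E,5R,6Z)-7-[(2S)-5-(bromomethyl)-6-oxo-3,6-dihydro-2H-pyran-2-yl]-3-methyl-5-(TBS-oxy)octa-2,6-dienal | O=C/C=C(\C)C[C@@H](O[Si](C)(C)C(C)(C)C)/C=C(/C)[C@@H]1CC=C(CBr)C(=O)O1 | intermediate
17 | (1(10)Z,2R,4E,6R,7S,9S)-6-hydroxy-2-(TBS-oxy)germacra-1(10),4,11(13)-trien-12,9-olide (bridged delta-lactone, present as its chromium alkoxide) | C=C1C(=O)O[C@H]2C[C@@H]1[C@H](O)/C=C(\C)C[C@@H](O[Si](C)(C)C(C)(C)C)/C=C2/C | intermediate (not isolated)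
18 | (1(10)Z,2R,4E,6R,7S,9S)-9-hydroxy-2-(TBS-oxy)germacra-1(10),4,11(13)-trien-12,6-olide | C=C1C(=O)O[C@@H]2/C=C(\C)C[C@@H](O[Si](C)(C)C(C)(C)C)/C=C(/C)[C@@H](O)C[C@@H]12 | intermediate
19 | ethyl but-2-ynoate | CCOC(=O)C#CC | starting material
20 | ethyl (2E)-2-[bis(2-methylpropyl)alumanyl]but-2-enoate (methyl cis to the ester) | CCOC(=O)/C(=C\C)[Al](CC(C)C)CC(C)C | intermediate (not isolated)
21 | ethyl (2Z)-2-(hydroxymethyl)but-2-enoate | CCOC(=O)/C(=C\C)CO | intermediate
22 | ethyl (2Z)-2-[(TBS-oxy)methyl]but-2-enoate | CCOC(=O)/C(=C\C)CO[Si](C)(C)C(C)(C)C | intermediate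
23 | (2Z)-2-[(TBS-oxy)methyl]but-2-enoic acid | OC(=O)/C(=C\C)CO[Si](C)(C)C(C)(C)C | intermediate
24 | (2Z)-2-[(TBS-oxy)methyl]but-2-enoic 2,4,6-trichlorobenzoic anhydride | O=C(OC(=O)/C(=C\C)CO[Si](C)(C)C(C)(C)C)c1c(Cl)cc(Cl)cc1Cl | intermediate (not isolated)
25 | (1(10)Z,2R,4E,6R,7S,9S)-2-(TBS-oxy)-9-({(2Z)-2-[(TBS-oxy)methyl]but-2-enoyl}oxy)germacra-1(10),4,11(13)-trien-12,6-olide | C=C1C(=O)O[C@@H]2/C=C(\C)C[C@@H](O[Si](C)(C)C(C)(C)C)/C=C(/C)[C@@H](OC(=O)/C(=C\C)CO[Si](C)(C)C(C)(C)C)C[C@@H]12 | intermediate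
26 | CNP0273961.1, (1(10)Z,2R,4E,6R,7S,9S)-2-hydroxy-9-{[(2Z)-2-(hydroxymethyl)but-2-enoyl]oxy}germacra-1(10),4,11(13)-trien-12,6-olide | C=C1C(=O)O[C@@H]2/C=C(\C)C[C@@H](O)/C=C(/C)[C@@H](OC(=O)/C(=C\C)CO)C[C@@H]12 | target

**Step count**
Total: 16 steps. Longest linear sequence: 13 steps (steps 1 to 11, then 15 and 16); steps 12 to 14 make the side-chain acid.

**Three steps most likely to fail, with fallbacks**

Step 11 is the largest risk: the bridged transition state is unproven, a ten-membered closure competes with oligomerisation, and the anti selectivity at C6 is an expectation, not a precedent. The fallback drops the lactone template and closes the ring from an acyclic bromomethyl enoate. It sets out from 11. The hydroxyl is protected with 4-methoxybenzyl trichloroacetimidate and catalytic La(OTf)3 to give the 4-methoxybenzyl ether of 11 F1. Cross-metathesis of F1 with methyl 2-(bromomethyl)acrylate (second-generation Hoveyda–Grubbs catalyst) gives the acyclic (Z)-2-(bromomethyl) enoate F2. Camphorsulfonic acid in methanol frees the primary allylic alcohol F3 and MnO2 gives the enal F4. CrCl2 in THF at high dilution, followed by acidic work-up to lactonise, gives the 9-O-(4-methoxybenzyl) germacranolide F5. DDQ in wet CH2Cl2 removes the benzyl ether and the fallback comes back to the route at 18. In this variant C6 and C7 are set by the macrocyclic transition state alone, so the diastereomer ratio has to be checked.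

Step 8 is the second risk: ring-closing metathesis onto a 1,1-disubstituted, electron-poor alkene that carries an allylic bromide may be slow or may decompose the catalyst. The fallback builds the lactone first and adds the bromomethyl group afterwards. It sets out from 11. Acryloyl chloride and Et3N give the acrylate F6, which closes easily with second-generation Grubbs catalyst to the unsubstituted dihydropyranone F7. Baylis–Hillman hydroxymethylation of F7 with aqueous formaldehyde and imidazole gives the 3-(hydroxymethyl) lactone F8, and CBr4/PPh3 converts the alcohol into the bromide, coming back to the route at 14.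

Step 15 is the third risk: angelate-type acids isomerise to the E (tiglate-type) isomer during activation, and the C9 alcohol is hindered. The fallback makes the acyl group on O9 by carbonylation instead of coupling a preformed acid. Crotonaldehyde is brominated and dehydrobrominated (Br2, then Et3N) to (2Z)-2-bromobut-2-enal F9, reduced with NaBH4/CeCl3 to (2Z)-2-bromobut-2-en-1-ol F10 and silylated to its TBS ether F11. Palladium-catalysed alkoxycarbonylation of F11 with 18 as the alcohol (Pd(OAc)2, Xantphos, CO at 1 atm, Et3N, toluene, 80 °C) replaces bromine by the ester carbonyl with retention of alkene geometry. The fallback sets out from 18 and comes back to the route at 25.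

**Further compounds**
F1 | step 11 | 1-({[(4S,5Z,7R,9E)-7,11-bis(TBS-oxy)-5,9-dimethylundeca-1,5,9-trien-4-yl]oxy}methyl)-4-methoxybenzene | CC(C)(C)[Si](C)(C)OC/C=C(\C)C[C@@H](O[Si](C)(C)C(C)(C)C)/C=C(/C)[C@@H](OCc1ccc(OC)cc1)CC=C
F2 | step 11 | methyl (2Z,5S,6Z,8R,10E)-2-(bromomethyl)-8,12-bis(TBS-oxy)-5-[(4-methoxybenzyl)oxy]-6,10-dimethyldodeca-2,6,10-trienoate | CC(C)(C)[Si](C)(C)OC/C=C(\C)C[C@@H](O[Si](C)(C)C(C)(C)C)/C=C(/C)[C@@H](OCc1ccc(OC)cc1)C/C=C(\CBr)C(=O)OC
F3 | step 11 | methyl (2Z,5S,6Z,8R,10E)-2-(bromomethyl)-12-hydroxy-5-[(4-methoxybenzyl)oxy]-6,10-dimethyl-8-(TBS-oxy)dodeca-2,6,10-trienoate | OC/C=C(\C)C[C@@H](O[Si](C)(C)C(C)(C)C)/C=C(/C)[C@@H](OCc1ccc(OC)cc1)C/C=C(\CBr)C(=O)OC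
F4 | step 11 | methyl (2Z,5S,6Z,8R,10E)-2-(bromomethyl)-5-[(4-methoxybenzyl)oxy]-6,10-dimethyl-12-oxo-8-(TBS-oxy)dodeca-2,6,10-trienoate | O=C/C=C(\C)C[C@@H](O[Si](C)(C)C(C)(C)C)/C=C(/C)[C@@H](OCc1ccc(OC)cc1)C/C=C(\CBr)C(=O)OC
F5 | step 11 | (1(10)Z,2R,4E,6R,7S,9S)-9-[(4-methoxybenzyl)oxy]-2-(TBS-oxy)germacra-1(10),4,11(13)-trien-12,6-olide | C=C1C(=O)O[C@@H]2/C=C(\C)C[C@@H](O[Si](C)(C)C(C)(C)C)/C=C(/C)[C@@H](OCc3ccc(OC)cc3)C[C@@H]12
F6 | step 8 | (4S,5Z,7R,9E)-7,11-bis(TBS-oxy)-5,9-dimethylundeca-1,5,9-trien-4-yl prop-2-enoate | CC(C)(C)[Si](C)(C)OC/C=C(\C)C[C@@H](O[Si](C)(C)C(C)(C)C)/C=C(/C)[C@@H](OC(=O)C=C)CC=C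
F7 | step 8 | (6S)-6-[(2Z,4R,6E)-4,8-bis(TBS-oxy)-6-methylocta-2,6-dien-2-yl]-5,6-dihydro-2H-pyran-2-one | CC(C)(C)[Si](C)(C)OC/C=C(\C)C[C@@H](O[Si](C)(C)C(C)(C)C)/C=C(/C)[C@@H]1CC=CC(=O)O1
F8 | step 8 | (6S)-6-[(2Z,4R,6E)-4,8-bis(TBS-oxy)-6-methylocta-2,6-dien-2-yl]-3-(hydroxymethyl)-5,6-dihydro-2H-pyran-2-one | CC(C)(C)[Si](C)(C)OC/C=C(\C)C[C@@H](O[Si](C)(C)C(C)(C)C)/C=C(/C)[C@@H]1CC=C(CO)C(=O)O1
F9 | step 15 | (2Z)-2-bromobut-2-enal | C/C=C(\Br)C=O
F10 | step 15 | (2Z)-2-bromobut-2-en-1-ol | C/C=C(\Br)CO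
F11 | step 15 | {[(2Z)-2-bromobut-2-en-1-yl]oxy}(tert-butyl)dimethylsilane | C/C=C(\Br)CO[Si](C)(C)C(C)(C)C
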